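**Plan**

1. The target is (−)-epigallocatechin 3-O-gallate-(4β→8)-(+)-catechin; suffix U marks atoms of the upper (galloylated) flavan, suffix L those of the lower (catechin) flavan. Retrosynthesis: remove 13 benzyl ethers; cut the interflavan bond C4(U)–C8(L) into a C4(U) cation and a C8(L) boron nucleophile; cut the gallate ester at O3(U); cut O1(L)–C8a(L) together with C8(L)–B in one aryne event; cut C2(L)–aryl (ketone synthesis) and C4(L)–C3(L) (epoxide opening).
2. Enabling feature: in ring A of the lower unit the ether carbon C8a(L) and the interflavan carbon C8(L) are neighbours, flanked by the 7-oxygen on one side and by C4a(L), which carries the tether C4(L)–C3(L)–C2(L)–O, on the other. An aryne across C8(L)≡C8a(L) can therefore take up O1(L) and a handle for C4(U) in one operation.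
3. Forward: fluoroarene → aryl lactate → α-benzyloxy ketone → anti alcohol (open chain of the lower unit) → aryne cascade closes ring C of the lower unit and borylates C8(L). In a second branch (−)-epigallocatechin is benzylated, oxidised at C4(U) and galloylated. Ipso coupling joins the flavans, and hydrogenolysis ends the route.
4. Stereochemistry: C3(L) from methyl (S)-glycidate; C2(L) by chelation-controlled ketone reduction; C2(U) and C3(U) from natural (−)-epigallocatechin; C4(U) by attack anti to the 3-galloyloxy and 2-aryl groups.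

Key step: step 7

Remark: 1,3,5-trifluorobenzene, methyl (S)-glycidate, 4-bromo-1,2-bis(benzyloxy)benzene, (−)-epigallocatechin and 3,4,5-tris(benzyloxy)benzoic acid are taken as commercial.

**Route**

Step 1
Reactants: 1 1,3,5-trifluorobenzene
Product: 2 1,3-bis(benzyloxy)-5-fluorobenzene
Conditions: BnOH (2.1 equiv), NaH, NMP, 0 → 90 °C
Reagents that add atoms: benzyl alcohol OCc1ccccc1
Why: Twofold nucleophilic aromatic substitution by benzyloxide should stop after two fluorides because each alkoxy group introduced lowers the reactivity of the remaining C–F bonds.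

Step 2
Reactants: 2 1,3-bis(benzyloxy)-5-fluorobenzene; 3 methyl (2S)-oxirane-2-carboxylate
Product: 6 methyl (2S)-3-[2,4-bis(benzyloxy)-6-fluorophenyl]-2-hydroxypropanoate, via aryllithium 4 (not isolated), via arylmagnesium bromide 5 (not isolated)
Conditions: n-BuLi, THF, −78 °C; MgBr2·OEt2; CuBr·SMe2 (10 mol %), 3, −40 → −20 °C; aq NH4Cl
Reagents that add atoms: none
Why: Directed ortho-lithiation should take place at the C–H flanked by fluorine and a benzyloxy group (the most acidic position), and after lithium–magnesium exchange the copper-catalysed aryl Grignard reagent should open the glycidate at its CH2 terminus (epoxide opening by an organocopper species), so the untouched (S) center becomes C3(L).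

Step 3
Reactants: 6 methyl (2S)-3-[2,4-bis(benzyloxy)-6-fluorophenyl]-2-hydroxypropanoate
Product: 7 methyl (2S)-2-(benzyloxy)-3-[2,4-bis(benzyloxy)-6-fluorophenyl]propanoate
Conditions: BnBr, Ag2O, Et2O, rt, dark
Reagents that add atoms: benzyl bromide BrCc1ccccc1
Why: Ag2O-mediated Williamson benzylation is mild enough to alkylate the α-hydroxy ester without enolisation, so the (S) center should be kept.

Step 4
Reactants: 7 methyl (2S)-2-(benzyloxy)-3-[2,4-bis(benzyloxy)-6-fluorophenyl]propanoate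
Product: 8 (2S)-2-(benzyloxy)-3-[2,4-bis(benzyloxy)-6-fluorophenyl]-N-methoxy-N-methylpropanamide
Conditions: MeNH(OMe)·HCl, iPrMgCl, THF, −20 → 0 °C
Reagents that add atoms: N,O-dimethylhydroxylamine hydrochloride CNOC.Cl
Why: Aminolysis of the methyl ester by the chloromagnesium amide of N,O-dimethylhydroxylamine should give the Weinreb amide without epimerising the α-alkoxy center.

Step 5
Reactants: 8 (2S)-2-(benzyloxy)-3-[2,4-bis(benzyloxy)-6-fluorophenyl]-N-methoxy-N-methylpropanamide; 9 4-bromo-1,2-bis(benzyloxy)benzene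
Product: 11 (2S)-2-(benzyloxy)-3-[2,4-bis(benzyloxy)-6-fluorophenyl]-1-[3,4-bis(benzyloxy)phenyl]propan-1-one, via arylmagnesium bromide 10 (not isolated)
Conditions: 9, Mg, THF; then 8, THF, 0 °C; cold aq NH4Cl
Reagents that add atoms: none
Why: Weinreb ketone synthesis, in which the aryl Grignard reagent adds only once because the chelated tetrahedral magnesium adduct collapses to the α-benzyloxy aryl ketone only on work-up.

Step 6
Reactants: 11 (2S)-2-(benzyloxy)-3-[2,4-bis(benzyloxy)-6-fluorophenyl]-1-[3,4-bis(benzyloxy)phenyl]propan-1-one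
Product: 12 (1R,2S)-2-(benzyloxy)-3-[2,4-bis(benzyloxy)-6-fluorophenyl]-1-[3,4-bis(benzyloxy)phenyl]propan-1-ol
Conditions: Zn(BH4)2, Et2O, −30 → 0 °C; aq NH4Cl
Reagents that add atoms: none
Why: Chelation-controlled reduction, in which zinc bridges the carbonyl and α-benzyloxy oxygens and hydride enters from the side of the α-hydrogen, should set C2(L) as (R), the anti (erythro) relationship that a 2,3-trans flavan needs.

Step 7
Reactants: 12 (1R,2S)-2-(benzyloxy)-3-[2,4-bis(benzyloxy)-6-fluorophenyl]-1-[3,4-bis(benzyloxy)phenyl]propan-1-ol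
Product: 17 potassium [(2R,3S)-3,5,7-tris(benzyloxy)-2-[3,4-bis(benzyloxy)phenyl]-3,4-dihydro-2H-chromen-8-yl]trifluoroborate, via dilithio species 13 (not isolated), via aryne alkoxide 14 (not isolated), via 8-lithioflavan 15 (not isolated), via lithium aryltrimethoxyborate 16 (not isolated)
Conditions: n-BuLi (2.1 equiv), THF (0.02 M), −78 °C, then → −30 °C; B(OMe)3, −78 °C → rt; aq KHF2, MeOH
Reagents that add atoms: trimethyl borate COB(OC)OC; potassium hydrogen difluoride [K+].[F-].F
Why: n-BuLi should first form the lithium alkoxide and then remove the ring-A proton between fluorine and the 7-benzyloxy group (the proton between the two benzyloxy groups lacks the acidifying ortho-fluorine), and on warming this ortho-fluoroaryllithium loses LiF to give the 3-alkoxy aryne C8(L)≡C8a(L). The closest known reaction types are the intramolecular addition of alkoxides to arynes that gives chromans and the three-component aryne couplings in which the aryl anion left by the nucleophile is trapped by an electrophile. Ring C of the lower unit closes in a 6-exo-dig mode by attack of the C2(L) alkoxide on C8a(L); the three-atom tether on C4a(L) can only reach this carbon, and the σ-withdrawing 7-benzyloxy group beside C8(L) makes the distal carbon C8a(L) the electrophilic end of the triple bond and stabilises the carbanion at C8(L). No stereocenter is formed, and since the new bond is O–C(aryl) the centers C2(L) and C3(L) are untouched and the (2R,3S) configuration of 12 is carried over. The resulting 2,6-dialkoxyaryllithium has no proton source (butane is the only conjugate acid present) and is captured by B(OMe)3 and fixed by KHF2, so the aryne takes up O1(L) and boron on neighbouring carbons in one operation. The selectivities needed are lithiation beside fluorine, internal O-attack over capture of the aryne by a second aryllithium (secured by high dilution) and six- over five-membered closure (secured because O3(L) is a benzyl ether and only O2(L) is anionic).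

Step 8
Reactants: 18 (−)-epigallocatechin
Product: 19 (2R,3R)-5,7-bis(benzyloxy)-2-[3,4,5-tris(benzyloxy)phenyl]-3,4-dihydro-2H-chromen-3-ol
Conditions: BnBr (5.5 equiv), K2CO3, degassed DMF, 0 °C → rt, argon
Reagents that add atoms: benzyl bromide BrCc1ccccc1
Why: Williamson etherification under carbonate conditions should alkylate the five phenols only, since the aliphatic 3-hydroxyl is not deprotonated, and the mild base and low temperature should leave the C2(U) and C3(U) centers untouched.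

Step 9
Reactants: 19 (2R,3R)-5,7-bis(benzyloxy)-2-[3,4,5-tris(benzyloxy)phenyl]-3,4-dihydro-2H-chromen-3-ol
Product: 20 (2R,3R,4S)-5,7-bis(benzyloxy)-4-(2-ethoxyethoxy)-2-[3,4,5-tris(benzyloxy)phenyl]-3,4-dihydro-2H-chromen-3-ol
Conditions: DDQ, 2-ethoxyethanol, CH2Cl2, rt
Reagents that add atoms: 2-ethoxyethanol CCOCCO
Why: DDQ abstracts hydride from the benzylic C4(U)–H activated by the ortho and para ether oxygens of ring A (benzylic oxidation), and the alcohol should capture the cation trans to the 3-hydroxyl to give the 4β-ether, whose configuration is not critical because this center is ionised again in step 11.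

Step 10
Reactants: 20 (2R,3R,4S)-5,7-bis(benzyloxy)-4-(2-ethoxyethoxy)-2-[3,4,5-tris(benzyloxy)phenyl]-3,4-dihydro-2H-chromen-3-ol; 21 3,4,5-tris(benzyloxy)benzoic acid
Product: 22 (2R,3R,4S)-5,7-bis(benzyloxy)-4-(2-ethoxyethoxy)-2-[3,4,5-tris(benzyloxy)phenyl]-3,4-dihydro-2H-chromen-3-yl 3,4,5-tris(benzyloxy)benzoate
Conditions: 21, DCC, DMAP, CH2Cl2, 0 °C → rt
Reagents that add atoms: none
Why: Steglich esterification acylates the secondary 3-hydroxyl under neutral conditions that should spare the acid-labile benzylic 4-ether and touch no stereocenter.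

Step 11
Reactants: 17 potassium [(2R,3S)-3,5,7-tris(benzyloxy)-2-[3,4-bis(benzyloxy)phenyl]-3,4-dihydro-2H-chromen-8-yl]trifluoroborate; 22 (2R,3R,4S)-5,7-bis(benzyloxy)-4-(2-ethoxyethoxy)-2-[3,4,5-tris(benzyloxy)phenyl]-3,4-dihydro-2H-chromen-3-yl 3,4,5-tris(benzyloxy)benzoate
Product: 23 (2R,3R,4R)-5,7-bis(benzyloxy)-4-[(2R,3S)-3,5,7-tris(benzyloxy)-2-[3,4-bis(benzyloxy)phenyl]-3,4-dihydro-2H-chromen-8-yl]-2-[3,4,5-tris(benzyloxy)phenyl]-3,4-dihydro-2H-chromen-3-yl 3,4,5-tris(benzyloxy)benzoate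
Conditions: BF3·OEt2, CH2Cl2/MeCN, 4 Å MS, −40 → −10 °C; aq NaHCO3
Reagents that add atoms: none
Why: BF3 ionises the C4(U)–O bond to the ring-A-stabilised benzylic cation, which the electron-rich aryltrifluoroborate should attack with its boron-bearing carbon (ipso-substitution of an aryltrifluoroborate by a stabilised carbocation, a Friedel–Crafts-type coupling), so the bond forms only at C8(L), and the nucleophile enters anti to the 2-aryl and 3-galloyloxy groups (the ester can shield the α face as an acyloxonium ion), which should set C4(U) as 4β (R).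

Step 12
Reactants: 23 (2R,3R,4R)-5,7-bis(benzyloxy)-4-[(2R,3S)-3,5,7-tris(benzyloxy)-2-[3,4-bis(benzyloxy)phenyl]-3,4-dihydro-2H-chromen-8-yl]-2-[3,4,5-tris(benzyloxy)phenyl]-3,4-dihydro-2H-chromen-3-yl 3,4,5-tris(benzyloxy)benzoate
Product: 24 (2R,3R,4R)-4-[(2R,3S)-2-(3,4-dihydroxyphenyl)-3,5,7-trihydroxy-3,4-dihydro-2H-chromen-8-yl]-5,7-dihydroxy-2-(3,4,5-trihydroxyphenyl)-3,4-dihydro-2H-chromen-3-yl 3,4,5-trihydroxybenzoate
Conditions: H2 (1 atm), Pd(OH)2/C, THF/MeOH/H2O, rt; filtration and freeze-drying under argon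
Reagents that add atoms: none
Why: Hydrogenolysis of the thirteen benzyl ethers should free all phenols and the 3-hydroxyl of the lower unit, while the gallate ester and the interflavan bond are stable to these neutral conditions.

**Compound list**

1 | 1,3,5-trifluorobenzene | Fc1cc(F)cc(F)c1 | starting material
2 | 1,3-bis(benzyloxy)-5-fluorobenzene | Fc1cc(OCc2ccccc2)cc(OCc2ccccc2)c1 | intermediate
3 | methyl (2S)-oxirane-2-carboxylate (methyl (S)-glycidate) | COC(=O)[C@@H]1CO1 | starting material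
4 | [2,4-bis(benzyloxy)-6-fluorophenyl]lithium | [Li]c1c(F)cc(OCc2ccccc2)cc1OCc1ccccc1 | intermediate
5 | [2,4-bis(benzyloxy)-6-fluorophenyl]magnesium bromide | Br[Mg]c1c(F)cc(OCc2ccccc2)cc1OCc1ccccc1 | intermediate
6 | methyl (2S)-3-[2,4-bis(benzyloxy)-6-fluorophenyl]-2-hydroxypropanoate | COC(=O)[C@@H](O)Cc1c(F)cc(OCc2ccccc2)cc1OCc1ccccc1 | intermediate
7 | methyl (2S)-2-(benzyloxy)-3-[2,4-bis(benzyloxy)-6-fluorophenyl]propanoate | COC(=O)[C@@H](OCc1ccccc1)Cc1c(F)cc(OCc2ccccc2)cc1OCc1ccccc1 | intermediate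
8 | (2S)-2-(benzyloxy)-3-[2,4-bis(benzyloxy)-6-fluorophenyl]-N-methoxy-N-methylpropanamide | CON(C)C(=O)[C@@H](OCc1ccccc1)Cc1c(F)cc(OCc2ccccc2)cc1OCc1ccccc1 | intermediate
9 | 4-bromo-1,2-bis(benzyloxy)benzene | Brc1ccc(OCc2ccccc2)c(OCc2ccccc2)c1 | starting material
10 | [3,4-bis(benzyloxy)phenyl]magnesium bromide | Br[Mg]c1ccc(OCc2ccccc2)c(OCc2ccccc2)c1 | intermediate
11 | (2S)-2-(benzyloxy)-3-[2,4-bis(benzyloxy)-6-fluorophenyl]-1-[3,4-bis(benzyloxy)phenyl]propan-1-one | O=C(c1ccc(OCc2ccccc2)c(OCc2ccccc2)c1)[C@@H](OCc1ccccc1)Cc1c(F)cc(OCc2ccccc2)cc1OCc1ccccc1 | intermediate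
12 | (1R,2S)-2-(benzyloxy)-3-[2,4-bis(benzyloxy)-6-fluorophenyl]-1-[3,4-bis(benzyloxy)phenyl]propan-1-ol | O[C@H](c1ccc(OCc2ccccc2)c(OCc2ccccc2)c1)[C@@H](OCc1ccccc1)Cc1c(F)cc(OCc2ccccc2)cc1OCc1ccccc1 | intermediate
13 | dilithio derivative of 12 (lithium alkoxide, lithium on the ring carbon between F and OBn) | [Li]O[C@H](c1ccc(OCc2ccccc2)c(OCc2ccccc2)c1)[C@@H](OCc1ccccc1)Cc1c(F)c([Li])c(OCc2ccccc2)cc1OCc1ccccc1 | intermediate
14 | lithium (1R,2S)-2-(benzyloxy)-3-[2,4-bis(benzyloxy)-5,6-didehydrophenyl]-1-[3,4-bis(benzyloxy)phenyl]propan-1-olate (aryne) | [Li]O[C@H](c1ccc(OCc2ccccc2)c(OCc2ccccc2)c1)[C@@H](OCc1ccccc1)CC1=C(OCc2ccccc2)C=C(OCc2ccccc2)C#C1 | intermediate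
15 | [(2R,3S)-3,5,7-tris(benzyloxy)-2-[3,4-bis(benzyloxy)phenyl]-3,4-dihydro-2H-chromen-8-yl]lithium | [Li]c1c(OCc2ccccc2)cc(OCc2ccccc2)c2c1O[C@H](c1ccc(OCc3ccccc3)c(OCc3ccccc3)c1)[C@@H](OCc1ccccc1)C2 | intermediate
16 | lithium [(2R,3S)-3,5,7-tris(benzyloxy)-2-[3,4-bis(benzyloxy)phenyl]-3,4-dihydro-2H-chromen-8-yl]trimethoxyborate | [Li+].CO[B-](OC)(OC)c1c(OCc2ccccc2)cc(OCc2ccccc2)c2c1O[C@H](c1ccc(OCc3ccccc3)c(OCc3ccccc3)c1)[C@@H](OCc1ccccc1)C2 | intermediate
17 | potassium [(2R,3S)-3,5,7-tris(benzyloxy)-2-[3,4-bis(benzyloxy)phenyl]-3,4-dihydro-2H-chromen-8-yl]trifluoroborate | [K+].F[B-](F)(F)c1c(OCc2ccccc2)cc(OCc2ccccc2)c2c1O[C@H](c1ccc(OCc3ccccc3)c(OCc3ccccc3)c1)[C@@H](OCc1ccccc1)C2 | intermediate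
18 | (−)-epigallocatechin, (2R,3R) | O[C@@H]1Cc2c(O)cc(O)cc2O[C@@H]1c1cc(O)c(O)c(O)c1 | starting material
19 | penta-O-benzyl derivative of 18: (2R,3R)-5,7-bis(benzyloxy)-2-[3,4,5-tris(benzyloxy)phenyl]-3,4-dihydro-2H-chromen-3-ol | O[C@@H]1Cc2c(OCc3ccccc3)cc(OCc3ccccc3)cc2O[C@@H]1c1cc(OCc2ccccc2)c(OCc2ccccc2)c(OCc2ccccc2)c1 | intermediate
20 | 4β-(2-ethoxyethoxy) derivative of 19, (2R,3R,4S), ether trans to O3 | O[C@@H]1[C@@H](OCCOCC)c2c(OCc3ccccc3)cc(OCc3ccccc3)cc2O[C@@H]1c1cc(OCc2ccccc2)c(OCc2ccccc2)c(OCc2ccccc2)c1 | intermediate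
21 | 3,4,5-tris(benzyloxy)benzoic acid | OC(=O)c1cc(OCc2ccccc2)c(OCc2ccccc2)c(OCc2ccccc2)c1 | starting material
22 | 3-O-[3,4,5-tris(benzyloxy)benzoyl] derivative of 20, (2R,3R,4S) | O=C(O[C@@H]1[C@@H](OCCOCC)c2c(OCc3ccccc3)cc(OCc3ccccc3)cc2O[C@@H]1c1cc(OCc2ccccc2)c(OCc2ccccc2)c(OCc2ccccc2)c1)c1cc(OCc2ccccc2)c(OCc2ccccc2)c(OCc2ccccc2)c1 | intermediate
23 | trideca-O-benzyl dimer: octa-O-benzyl-epigallocatechin gallate-(4β→8)-penta-O-benzylcatechin, upper (2R,3R,4R), lower (2R,3S) | O=C(O[C@@H]1[C@@H](c2c(OCc3ccccc3)cc(OCc3ccccc3)c3c2O[C@H](c2ccc(OCc4ccccc4)c(OCc4ccccc4)c2)[C@@H](OCc2ccccc2)C3)c2c(OCc3ccccc3)cc(OCc3ccccc3)cc2O[C@@H]1c1cc(OCc2ccccc2)c(OCc2ccccc2)c(OCc2ccccc2)c1)c1cc(OCc2ccccc2)c(OCc2ccccc2)c(OCc2ccccc2)c1 | intermediate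
24 | (−)-epigallocatechin 3-O-gallate-(4β→8)-(+)-catechin, upper (2R,3R,4R), lower (2R,3S) | O=C(O[C@@H]1[C@@H](c2c(O)cc(O)c3c2O[C@H](c2ccc(O)c(O)c2)[C@@H](O)C3)c2c(O)cc(O)cc2O[C@@H]1c1cc(O)c(O)c(O)c1)c1cc(O)c(O)c(O)c1 | target

**Step count and risks**

Total step count: 12. Longest linear sequence: 9 (steps 1 to 7, then 11 and 12); steps 8 to 10 form the second branch.

Steps most likely to fail:

1. Step 7. What may go wrong: metalation at a benzylic OCH2 or at the ring-A position between the two benzyloxy groups instead of beside fluorine; capture of the aryne by a second aryllithium instead of by the internal alkoxide; proton transfer from a benzylic OCH2 to the C8(L) carbanion before borylation. The fallback sets out from 12 and returns at 17. The ring is closed without an aryne by intramolecular SNAr of the potassium alkoxide on the aryl fluoride (KOtBu, DMF, 80 °C; both benzyloxy groups are meta to fluorine and do not deactivate the ipso carbon), which should give (2R,3S)-3,5,7-tris(benzyloxy)-2-[3,4-bis(benzyloxy)phenyl]-3,4-dihydro-2H-chromene F1. Electrophilic bromination (NBS, CH2Cl2, −20 °C) at the most nucleophilic free position C8 should then give the 8-bromo flavan F2. Bromine–lithium exchange (n-BuLi, THF, −78 °C) gives 15 at a temperature where it is stable, and borylation via 16 with B(OMe)3 and KHF2 leads to 17.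

2. Step 11. What may go wrong: the cation may be consumed by ring A of a second molecule of the electrophile (self-condensation, oligomer formation) faster than by the hindered boron-bearing carbon. Protodeboronation is less serious, since the C8–H flavan so formed couples at the same carbon under the same conditions. The fallback sets out from 19 and returns at 24 and uses a blocking group. NBS (CH2Cl2, −20 °C) should brominate C8(U) of 19 to give the 8-bromo penta-O-benzyl flavan-3-ol F3. DDQ and 2-ethoxyethanol then give the 8-bromo 4β-(2-ethoxyethoxy) alcohol F4, and esterification with 21 (DCC, DMAP, CH2Cl2) gives the 8-bromo galloylated electrophile F5, whose ring A is deactivated and blocked at its most nucleophilic position. Coupling with 17 (BF3·OEt2, CH2Cl2/MeCN, −40 °C) gives the 8-bromo protected dimer F6. Hydrogenolysis in the presence of base (H2, Pd(OH)2/C, Et3N, THF/MeOH) removes bromine and all benzyl groups to give 24.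

3. Step 2. What may go wrong: the di-ortho-substituted aryl copper species may open the epoxide so slowly that addition to the ester, bromohydrin formation by the magnesium salt or loss of metal fluoride from the metalated fluoroarene take over. The fallback sets out from 2 and returns at 6, and builds the lactate by olefination and asymmetric hydrogenation instead of epoxide opening. Aryllithium 4 is quenched with DMF at −78 °C to give 2,4-bis(benzyloxy)-6-fluorobenzaldehyde F7. Horner–Wadsworth–Emmons reaction with methyl 2-acetoxy-2-(dimethoxyphosphoryl)acetate (LiCl, DBU, MeCN) gives methyl (Z)-2-acetoxy-3-[2,4-bis(benzyloxy)-6-fluorophenyl]prop-2-enoate F8. Enantioselective hydrogenation with [Rh(cod)((S,S)-Et-DuPHOS)]OTf (H2, MeOH; the antipodal ligand is used if the sense proves opposite) should give methyl (2S)-2-acetoxy-3-[2,4-bis(benzyloxy)-6-fluorophenyl]propanoate F9, and methanolysis (K2CO3, MeOH, 0 °C) gives 6.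

**Further compounds**

F1 | step 7 | (2R,3S)-3,5,7-tris(benzyloxy)-2-[3,4-bis(benzyloxy)phenyl]-3,4-dihydro-2H-chromene | c1c(OCc2ccccc2)cc(OCc2ccccc2)c2c1O[C@H](c1ccc(OCc3ccccc3)c(OCc3ccccc3)c1)[C@@H](OCc1ccccc1)C2
F2 | step 7 | (2R,3S)-8-bromo-3,5,7-tris(benzyloxy)-2-[3,4-bis(benzyloxy)phenyl]-3,4-dihydro-2H-chromene | Brc1c(OCc2ccccc2)cc(OCc2ccccc2)c2c1O[C@H](c1ccc(OCc3ccccc3)c(OCc3ccccc3)c1)[C@@H](OCc1ccccc1)C2
F3 | step 11 | 8-bromo derivative of 19, (2R,3R) | O[C@@H]1Cc2c(OCc3ccccc3)cc(OCc3ccccc3)c(Br)c2O[C@@H]1c1cc(OCc2ccccc2)c(OCc2ccccc2)c(OCc2ccccc2)c1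
F4 | step 11 | 8-bromo derivative of 20, 4β-(2-ethoxyethoxy), (2R,3R,4S) | O[C@@H]1[C@@H](OCCOCC)c2c(OCc3ccccc3)cc(OCc3ccccc3)c(Br)c2O[C@@H]1c1cc(OCc2ccccc2)c(OCc2ccccc2)c(OCc2ccccc2)c1
F5 | step 11 | 8-bromo derivative of 22, 4β-(2-ethoxyethoxy), (2R,3R,4S) | O=C(O[C@@H]1[C@@H](OCCOCC)c2c(OCc3ccccc3)cc(OCc3ccccc3)c(Br)c2O[C@@H]1c1cc(OCc2ccccc2)c(OCc2ccccc2)c(OCc2ccccc2)c1)c1cc(OCc2ccccc2)c(OCc2ccccc2)c(OCc2ccccc2)c1
F6 | step 11 | 8-bromo derivative (upper unit) of 23, same spatial arrangement as 23 | O=C(O[C@@H]1[C@@H](c2c(OCc3ccccc3)cc(OCc3ccccc3)c3c2O[C@H](c2ccc(OCc4ccccc4)c(OCc4ccccc4)c2)[C@@H](OCc2ccccc2)C3)c2c(OCc3ccccc3)cc(OCc3ccccc3)c(Br)c2O[C@@H]1c1cc(OCc2ccccc2)c(OCc2ccccc2)c(OCc2ccccc2)c1)c1cc(OCc2ccccc2)c(OCc2ccccc2)c(OCc2ccccc2)c1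
F7 | step 2 | 2,4-bis(benzyloxy)-6-fluorobenzaldehyde | O=Cc1c(F)cc(OCc2ccccc2)cc1OCc1ccccc1
F8 | step 2 | methyl (Z)-2-acetoxy-3-[2,4-bis(benzyloxy)-6-fluorophenyl]prop-2-enoate | COC(=O)/C(OC(C)=O)=C/c1c(F)cc(OCc2ccccc2)cc1OCc1ccccc1
F9 | step 2 | methyl (2S)-2-acetoxy-3-[2,4-bis(benzyloxy)-6-fluorophenyl]propanoate | COC(=O)[C@@H](OC(C)=O)Cc1c(F)cc(OCc2ccccc2)cc1OCc1ccccc1
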